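**Plan**
- Retrosynthesis cuts, in order: the two O–Si bonds at O5 and O7; C2–C3 of ring C (key cut); the acetal bond O1–C2; then the aryl–dienyl and aryl–prenyl bonds of ring B.
- Enabling feature: C2 carries O1 and the p-methoxyaryl ring B, so a cation at C2 is stabilised twice; C3 is the α-carbon of the C4 ketone on ring A and can serve as a silyl enol ether.
- Forward: the ring B aldehyde is built from 3-bromo-4-hydroxybenzaldehyde (iodination, O-methylation, Stille prenylation, Suzuki dienylation), joined as its α-chloro methyl ether to bis-silylated phloroacetophenone (O1–C2), the ketone is turned into its enol silane, and ring C closes last.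
- Stereochemistry: the only stereocentre, C2 (S), comes from the chiral counter-anion in the cyclisation; the E diene comes from syn-hydroboration of the enyne and is retained in the Suzuki coupling.
- Protecting groups: the ring A phenols travel as TIPS ethers (sturdier than TBS towards NaH and KN(SiMe3)2), the enol ether is TBS; both aryl silyl ethers fall in one mild fluoride step.

Key step: step 10

Assumption: the sense of induction of the chiral acid cannot be derived from the substrate; the catalyst antipode that gives 2S is fixed in a first small run, both antipodes being available from (R)- and (S)-BINOL.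

**Step 1**
Reactants: 1 3-bromo-4-hydroxybenzaldehyde
Product: 2 3-bromo-4-hydroxy-5-iodobenzaldehyde
Conditions: NIS (1.05 equiv), AcOH, rt
Reagents that add atoms: N-iodosuccinimide O=C1CCC(=O)N1I
Why: Electrophilic aromatic iodination; the phenol directs to its only free ortho position, the para position being blocked by the formyl group.

**Step 2**
Reactants: 2 3-bromo-4-hydroxy-5-iodobenzaldehyde
Product: 3 3-bromo-5-iodo-4-methoxybenzaldehyde
Conditions: MeI, K2CO3, DMF, rt
Reagents that add atoms: iodomethane CI
Why: Williamson O-methylation of the acidic 2,6-dihalophenol installs the ring B methoxy group before the metal-catalysed couplings.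

**Step 3**
Reactants: 3 3-bromo-5-iodo-4-methoxybenzaldehyde; 4 tributyl(3-methylbut-2-enyl)stannane
Product: 5 3-bromo-4-methoxy-5-(3-methylbut-2-enyl)benzaldehyde
Conditions: Pd(PPh3)4 (5 mol %), DMF, 70 °C
Reagents that add atoms: none
Why: Stille coupling; zerovalent palladium inserts into the carbon–iodine bond much faster than into the carbon–bromine bond, and the allyl-type stannane should couple at its less substituted terminus to give the linear prenyl arene.

**Step 4**
Reactants: 6 2-methylbut-1-en-3-yne
Product: 7 4,4,5,5-tetramethyl-2-[(1E)-3-methylbuta-1,3-dienyl]-1,3,2-dioxaborolane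
Conditions: pinacolborane, Cp2Zr(H)Cl (5 mol %), Et3N (10 mol %), CH2Cl2, rt to 40 °C
Reagents that add atoms: pinacolborane CC1(C)OBOC1(C)C
Why: Zirconium-catalysed hydroboration of the terminal alkyne; syn addition of H–B puts boron on the terminal carbon and fixes the E geometry, while the 1,1-disubstituted alkene is left alone.

**Step 5**
Reactants: 5 3-bromo-4-methoxy-5-(3-methylbut-2-enyl)benzaldehyde; 7 4,4,5,5-tetramethyl-2-[(1E)-3-methylbuta-1,3-dienyl]-1,3,2-dioxaborolane
Product: 8 4-methoxy-3-[(1E)-3-methylbuta-1,3-dienyl]-5-(3-methylbut-2-enyl)benzaldehyde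
Conditions: PdCl2(dppf) (3 mol %), K3PO4, 1,4-dioxane/H2O, 70 °C
Reagents that add atoms: none
Why: Suzuki–Miyaura coupling at the remaining aryl bromide proceeds with retention of the alkene geometry, and the aldehyde and prenyl group tolerate the mild aqueous base.

**Step 6**
Reactants: 8 4-methoxy-3-[(1E)-3-methylbuta-1,3-dienyl]-5-(3-methylbut-2-enyl)benzaldehyde
Product: 9 5-(dimethoxymethyl)-2-methoxy-1-[(1E)-3-methylbuta-1,3-dienyl]-3-(3-methylbut-2-enyl)benzene
Conditions: HC(OMe)3, MeOH, PPTS (cat.), rt; Et3N quench
Reagents that add atoms: trimethyl orthoformate COC(OC)OC; methanol CO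
Why: Acid-catalysed acetalisation driven by the orthoformate as water scavenger; PPTS is too weak an acid to add methanol to the diene or the prenyl alkene.

**Step 7**
Reactants: 10 2,4,6-trihydroxyacetophenone
Product: 11 1-[2-hydroxy-4,6-bis(triisopropylsilyloxy)phenyl]ethanone
Conditions: TIPSCl (2.1 equiv), imidazole, DMF, 0 °C to rt
Reagents that add atoms: triisopropylsilyl chloride CC(C)[Si](Cl)(C(C)C)C(C)C
Why: Phenol silylation; the hydroxyl that remains is the one hydrogen-bonded to the acetyl carbonyl and therefore the least nucleophilic, as in the usual two-fold protection of phloroacetophenone.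

**Step 8**
Reactants: 9 5-(dimethoxymethyl)-2-methoxy-1-[(1E)-3-methylbuta-1,3-dienyl]-3-(3-methylbut-2-enyl)benzene; 11 1-[2-hydroxy-4,6-bis(triisopropylsilyloxy)phenyl]ethanone
Product: 14 racemic mixed methyl aryl acetal 1-[2-{methoxy[4-methoxy-3-((1E)-3-methylbuta-1,3-dienyl)-5-(3-methylbut-2-enyl)phenyl]methoxy}-4,6-bis(triisopropylsilyloxy)phenyl]ethanone, via α-chloro methyl ether 12 (not isolated), via sodium phenoxide 13 (not isolated)
Conditions: 9 (1.2 equiv), AcCl (1.05 equiv), ZnBr2 (0.1 mol %), toluene, 0 °C to rt; cannulated into 11 + NaH (1.05 equiv), THF, 0 °C to rt; NaHCO3 work-up, Et3N-deactivated silica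
Reagents that add atoms: none
Why: Zinc-catalysed exchange of one acetal methoxide for chloride with acetyl chloride gives the α-chloro ether, which O-alkylates the sodium phenoxide in the SN1-like Williamson manner of a MOM protection; the acetal carbon is formed racemic, which does not matter because it is ionised in step 10.

**Step 9**
Reactants: 14 racemic mixed methyl aryl acetal ketone
Product: 16 tert-butyldimethylsilyl enol ether of 14 (racemic at the acetal carbon), via potassium enolate 15 (not isolated)
Conditions: KN(SiMe3)2 (1.15 equiv), THF, −78 °C; TBSCl (1.3 equiv), −78 to −20 °C; pentane/pH 7 buffer, Et3N-deactivated silica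
Reagents that add atoms: tert-butyldimethylsilyl chloride CC(C)(C)[Si](C)(C)Cl
Why: Kinetic deprotonation of the methyl ketone and O-silylation of the potassium enolate (silyl enol ether formation) under purely basic conditions, which spare the acid-labile mixed acetal and the aryl TIPS ethers where a silyl triflate/amine protocol would not.

**Step 10**
Reactants: 16 tert-butyldimethylsilyl enol ether of the mixed acetal
Product: 17 (2S)-2-{4-methoxy-3-[(1E)-3-methylbuta-1,3-dienyl]-5-(3-methylbut-2-enyl)phenyl}-5,7-bis(triisopropylsilyloxy)chroman-4-one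
Conditions: chiral IDPi acid HX* (imidodiphosphorimidate from two 3,3'-diaryl-BINOL units, N-triflyl; 5 mol %), toluene (0.02 M), −60 °C; Et3N quench
Reagents that add atoms: none
Why: Proposed new method: the strong chiral acid HX*, or the silylated form TBS–X* that it takes on after protodesilylating a few percent of 16, activates the open and more basic methoxy oxygen of the acetal, MeOTBS departs, and the planar cation O1=C2(+), stabilised by O1 and by the p-methoxyaryl ring B, stays paired with the confined anion while the enol silane carbon C3 adds to C2 and the silyl group is handed on to the next acetal. The closest known reaction types are the chiral-acid or hydrogen-bond-donor catalysed Mukaiyama-type additions of silyl enol ethers to acetal-derived oxocarbenium ions and, for the geometry of closure, the oxa-Pictet–Spengler cyclisation. Ring C closes in a 6-(enolendo)-endo-trig mode, the C3=C4 enol bond and the O1=C2 cation bond both lying inside the new ring. The single new stereocentre C2 is controlled by the chiral counter-anion, which covers one face of the cation; the substrate offers no bias because its racemic acetal centre becomes planar on ionisation. The step needs face selectivity (catalyst), ionisation by loss of methoxide instead of the ring A phenol (the OMe oxygen is more basic and less hindered, and MeOTBS does not return) and C3–C2 regiochemistry, which the tether through ring A secures since only this bond gives a six-membered ring. The cation should form at −60 °C under acid too dilute to touch the diene, the prenyl group or the aryl silyl ethers, and no ring-opened enone, the usual racemisation channel of flavanones, can arise.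

**Step 11**
Reactants: 17 (2S)-5,7-bis(triisopropylsilyloxy)flavanone
Product: 18 (2S)-5,7-dihydroxy-2-{4-methoxy-3-[(1E)-3-methylbuta-1,3-dienyl]-5-(3-methylbut-2-enyl)phenyl}chroman-4-one
Conditions: KHF2 (6 equiv), MeOH, rt
Reagents that add atoms: none
Why: Fluoride cleavage of the two carbonyl-activated aryl silyl ethers in a weakly acidic medium, which should neither open the flavanone to its chalcone (no loss of C2 configuration) nor affect the diene.

**Compound list**
1 | 3-bromo-4-hydroxybenzaldehyde | O=Cc1ccc(O)c(Br)c1 | starting material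
2 | 3-bromo-4-hydroxy-5-iodobenzaldehyde | O=Cc1cc(Br)c(O)c(I)c1 | intermediate
3 | 3-bromo-5-iodo-4-methoxybenzaldehyde | COc1c(Br)cc(C=O)cc1I | intermediate
4 | tributyl(3-methylbut-2-enyl)stannane | CCCC[Sn](CCCC)(CCCC)CC=C(C)C | starting material
5 | 3-bromo-4-methoxy-5-(3-methylbut-2-enyl)benzaldehyde | COc1c(Br)cc(C=O)cc1CC=C(C)C | intermediate
6 | 2-methylbut-1-en-3-yne | C=C(C)C#C | starting material
7 | 4,4,5,5-tetramethyl-2-[(1E)-3-methylbuta-1,3-dienyl]-1,3,2-dioxaborolane | C=C(C)/C=C/B1OC(C)(C)C(C)(C)O1 | intermediate
8 | 4-methoxy-3-[(1E)-3-methylbuta-1,3-dienyl]-5-(3-methylbut-2-enyl)benzaldehyde | C=C(C)/C=C/c1cc(C=O)cc(CC=C(C)C)c1OC | intermediate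
9 | 5-(dimethoxymethyl)-2-methoxy-1-[(1E)-3-methylbuta-1,3-dienyl]-3-(3-methylbut-2-enyl)benzene | C=C(C)/C=C/c1cc(C(OC)OC)cc(CC=C(C)C)c1OC | intermediate
10 | 2,4,6-trihydroxyacetophenone | CC(=O)c1c(O)cc(O)cc1O | starting material
11 | 1-[2-hydroxy-4,6-bis(triisopropylsilyloxy)phenyl]ethanone | CC(=O)c1c(O)cc(O[Si](C(C)C)(C(C)C)C(C)C)cc1O[Si](C(C)C)(C(C)C)C(C)C | intermediate
12 | 5-[chloro(methoxy)methyl]-2-methoxy-1-[(1E)-3-methylbuta-1,3-dienyl]-3-(3-methylbut-2-enyl)benzene (racemic, not isolated) | C=C(C)/C=C/c1cc(C(Cl)OC)cc(CC=C(C)C)c1OC | intermediate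
13 | sodium 2-acetyl-3,5-bis(triisopropylsilyloxy)phenoxide (not isolated) | CC(=O)c1c([O-])cc(O[Si](C(C)C)(C(C)C)C(C)C)cc1O[Si](C(C)C)(C(C)C)C(C)C.[Na+] | intermediate
14 | 1-[2-{methoxy[4-methoxy-3-((1E)-3-methylbuta-1,3-dienyl)-5-(3-methylbut-2-enyl)phenyl]methoxy}-4,6-bis(triisopropylsilyloxy)phenyl]ethanone (racemic at the acetal carbon) | CC(=O)c1c(OC(OC)c2cc(/C=C/C(C)=C)c(OC)c(CC=C(C)C)c2)cc(O[Si](C(C)C)(C(C)C)C(C)C)cc1O[Si](C(C)C)(C(C)C)C(C)C | intermediate
15 | potassium enolate of 14 (not isolated) | C=C([O-])c1c(OC(OC)c2cc(/C=C/C(C)=C)c(OC)c(CC=C(C)C)c2)cc(O[Si](C(C)C)(C(C)C)C(C)C)cc1O[Si](C(C)C)(C(C)C)C(C)C.[K+] | intermediate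
16 | tert-butyldimethylsilyl enol ether of 14: tert-butyl{1-[2-{methoxy[aryl]methoxy}-4,6-bis(triisopropylsilyloxy)phenyl]ethenyloxy}dimethylsilane, aryl = 4-methoxy-3-[(1E)-3-methylbuta-1,3-dienyl]-5-(3-methylbut-2-enyl)phenyl (racemic at the acetal carbon) | C=C(O[Si](C)(C)C(C)(C)C)c1c(OC(OC)c2cc(/C=C/C(C)=C)c(OC)c(CC=C(C)C)c2)cc(O[Si](C(C)C)(C(C)C)C(C)C)cc1O[Si](C(C)C)(C(C)C)C(C)C | intermediate
17 | (2S)-2-{4-methoxy-3-[(1E)-3-methylbuta-1,3-dienyl]-5-(3-methylbut-2-enyl)phenyl}-5,7-bis(triisopropylsilyloxy)chroman-4-one | C=C(C)/C=C/c1cc([C@@H]2CC(=O)c3c(O[Si](C(C)C)(C(C)C)C(C)C)cc(O[Si](C(C)C)(C(C)C)C(C)C)cc3O2)cc(CC=C(C)C)c1OC | intermediate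
18 | (2S)-5,7-dihydroxy-2-{4-methoxy-3-[(1E)-3-methylbuta-1,3-dienyl]-5-(3-methylbut-2-enyl)phenyl}chroman-4-one | C=C(C)/C=C/c1cc([C@@H]2CC(=O)c3c(O)cc(O)cc3O2)cc(CC=C(C)C)c1OC | target

**Step count**
Total: 11 steps. Longest linear sequence: 9 steps (steps 1, 2, 3, 5, 6, 8, 9, 10, 11, from 3-bromo-4-hydroxybenzaldehyde).

**Steps most likely to fail**

Step 10. The counter-anion may discriminate poorly between the two faces of the cation. Ionisation may also run the other way, with loss of the ring A aryloxy group followed by intermolecular addition of the enol silane. The fallback sets out from 8 and 11 and forms ring C through O1–C2 by known chemistry. The dianion of 11 (LiN(SiMe3)2, 2.2 equiv, THF, −78 °C) is added to aldehyde 8 to give the racemic aldol 3-hydroxy-1-[2-hydroxy-4,6-bis(triisopropylsilyloxy)phenyl]-3-arylpropan-1-one F1. Mesylation of the benzylic alcohol and E1cB elimination (MsCl, Et3N, CH2Cl2, 0 °C; the hydrogen-bonded phenol reacts more slowly) gives the (E)-2'-hydroxychalcone F2. The organocatalytic enantioselective intramolecular oxa-Michael addition (quinine- or quinidine-derived bifunctional thiourea, whichever gives the (2S)-flavanone; toluene, rt) then closes the ring and rejoins the route at 17. Selectivity of this cyclisation on simple chalcones is moderate, so enrichment by crystallisation or chromatography on a chiral phase may be needed.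

Step 8. The cation-like chloro ether may alkylate the electron-rich ring A at carbon or be captured by the prenyl or diene alkenes, and the mixed acetal may hydrolyse during isolation. The fallback sets out from 9 and 11 and replaces the halide electrophile by a salt made under buffered basic conditions. Acetal 9 with Et3SiOTf and 2,4,6-collidine (CH2Cl2, 0 °C) gives the 1-(α-methoxybenzyl)-2,4,6-trimethylpyridinium triflate F3. Such salts pass their alkoxyalkyl group on to oxygen nucleophiles, and addition of phenoxide 13 (from 11 and NaH in THF) should give 14, where the route is rejoined.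

Step 3. Transmetalation may deliver the stannane through its γ-terminus (reverse prenyl isomer), and discrimination between iodide and bromide may erode at the temperature needed. The fallback sets out from 3. Stille coupling with allyltributylstannane (Pd(PPh3)4, DMF, 70 °C), whose allyl group has no regiochemical ambiguity, gives 3-bromo-4-methoxy-5-(prop-2-enyl)benzaldehyde F4. Cross-metathesis with 2-methylbut-2-ene (second-generation Grubbs catalyst RuCl2(H2IMes)(PCy3)(=CHPh), CH2Cl2, 40 °C) builds the trisubstituted alkene before any diene is present and rejoins the route at 5.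

**Further compounds**
F1 | step 10 | 3-hydroxy-1-[2-hydroxy-4,6-bis(triisopropylsilyloxy)phenyl]-3-{4-methoxy-3-[(1E)-3-methylbuta-1,3-dienyl]-5-(3-methylbut-2-enyl)phenyl}propan-1-one (racemic) | CC(C)=CCc1cc(C(O)CC(=O)c2c(O)cc(O[Si](C(C)C)(C(C)C)C(C)C)cc2O[Si](C(C)C)(C(C)C)C(C)C)cc(/C=C/C(C)=C)c1OC
F2 | step 10 | (2E)-1-[2-hydroxy-4,6-bis(triisopropylsilyloxy)phenyl]-3-{4-methoxy-3-[(1E)-3-methylbuta-1,3-dienyl]-5-(3-methylbut-2-enyl)phenyl}prop-2-en-1-one | CC(C)=CCc1cc(/C=C/C(=O)c2c(O)cc(O[Si](C(C)C)(C(C)C)C(C)C)cc2O[Si](C(C)C)(C(C)C)C(C)C)cc(/C=C/C(C)=C)c1OC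
F3 | step 8 | 1-{methoxy[4-methoxy-3-((1E)-3-methylbuta-1,3-dienyl)-5-(3-methylbut-2-enyl)phenyl]methyl}-2,4,6-trimethylpyridinium trifluoromethanesulfonate (racemic) | COC(c1cc(/C=C/C(C)=C)c(OC)c(CC=C(C)C)c1)[n+]1c(C)cc(C)cc1C.[O-]S(=O)(=O)C(F)(F)F
F4 | step 3 | 3-bromo-4-methoxy-5-(prop-2-enyl)benzaldehyde | COc1c(Br)cc(C=O)cc1CC=C
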